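**Retrosynthetic overview**

1. The target is quercetin 3',4'-bis(hydrogen sulfate) (flavone numbering). The last operations are sulfation of the ring B catechol and hydrogenolysis of the benzyl ethers at O3 and O7. The chelated 5-OH is left unprotected.
2. The strategy rests on two features: ring C (O1, C2, C3–O, C4=O) is the 3-oxygenated 4-pyranone of kojic acid, and ring A is a 5,7-dioxygenated benzene fused to its C4a=C8a bond.
3. Ring A is therefore cut into a vinylketene (C5 and C8 on the pyranone C8a=C4a bond, from a pyranone-2-carbonyl diazoketone) and an alkynyl ether (C6, C7). This is a Danheiser benzannulation forming C5–C6, C7–C8 and C4a–C5.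
4. Ring order: ring C comes preformed from kojic acid, ring B is attached at C2 by Suzuki coupling, and ring A is built last.

Key step: step 10

Assumption: the target is drawn as the free bis(hydrogen sulfate). Such acids hydrolyse under their own acidity, so the material is carried as the bis(triethylammonium) salt and the free acid is released only in the last operation, cold, and freeze-dried at once.

**Route**

Step 1
Reactants: 1 kojic acid
Product: 2 2-bromo-3-hydroxy-6-(hydroxymethyl)-4H-pyran-4-one (6-bromokojic acid)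
Conditions: NBS, MeCN–H2O, 0 °C to rt
Reagents that add atoms: N-bromosuccinimide, O=C1CCC(=O)N1Br
Why: Electrophilic bromination of the enol (SEAr-type halogenation) should go to C6, the position ortho to the enolic hydroxyl and the only one it activates.

Step 2
Reactants: 2 2-bromo-3-hydroxy-6-(hydroxymethyl)-4H-pyran-4-one
Product: 3 3-(benzyloxy)-2-bromo-6-(hydroxymethyl)-4H-pyran-4-one
Conditions: BnBr, K2CO3, DMF, rt
Reagents that add atoms: benzyl bromide, BrCc1ccccc1
Why: Williamson ether synthesis in which K2CO3 ionizes only the acidic enolic hydroxyl, so the primary alcohol should stay free.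

Step 3
Reactants: 4 4-bromocatechol, 5 dichlorodiphenylmethane
Product: 6 5-bromo-2,2-diphenyl-1,3-benzodioxole
Conditions: neat, 170 °C, N2 stream
Reagents that add atoms: none
Why: Thermal double substitution of the gem-dichloride by the two catechol oxygens (ketalization with loss of HCl) should give the diphenylmethylene ketal, which is stable to base and mild oxidants and is removed later by aqueous acid.

Step 4
Reactants: 6 5-bromo-2,2-diphenyl-1,3-benzodioxole
Product: 7 2-(2,2-diphenyl-1,3-benzodioxol-5-yl)-4,4,5,5-tetramethyl-1,3,2-dioxaborolane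
Conditions: B2pin2, PdCl2(dppf), KOAc, dioxane, 90 °C
Reagents that add atoms: bis(pinacolato)diboron, CC1(C)OB(OC1(C)C)B1OC(C)(C)C(C)(C)O1
Why: Miyaura borylation of the aryl bromide, to which the ketal is inert.

Step 5
Reactants: 3 3-(benzyloxy)-2-bromo-6-(hydroxymethyl)-4H-pyran-4-one, 7 2-(2,2-diphenyl-1,3-benzodioxol-5-yl)-4,4,5,5-tetramethyl-1,3,2-dioxaborolane
Product: 8 3-(benzyloxy)-2-(2,2-diphenyl-1,3-benzodioxol-5-yl)-6-(hydroxymethyl)-4H-pyran-4-one
Conditions: Pd(PPh3)4, K2CO3, dioxane–H2O (5:1), 85 °C
Reagents that add atoms: none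
Why: Suzuki–Miyaura coupling, in which the C–Br bond at the β-carbon of the pyranone enone (a vinylogous acyl bromide) should add readily to zerovalent palladium and the boronate delivers ring B to the future C2 of the flavone.

Step 6
Reactants: 8 3-(benzyloxy)-2-(2,2-diphenyl-1,3-benzodioxol-5-yl)-6-(hydroxymethyl)-4H-pyran-4-one
Product: 9 5-(benzyloxy)-6-(2,2-diphenyl-1,3-benzodioxol-5-yl)-4-oxo-4H-pyran-2-carboxylic acid
Conditions: TEMPO (cat.), PhI(OAc)2, MeCN–H2O (1:1), rt
Reagents that add atoms: water, O
Why: Oxoammonium (TEMPO) oxidation with PhI(OAc)2 as terminal oxidant should take the primary alcohol through the aldehyde hydrate to the acid under near-neutral conditions that spare the ketal and the benzyl ether.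

Step 7
Reactants: 9 5-(benzyloxy)-6-(2,2-diphenyl-1,3-benzodioxol-5-yl)-4-oxo-4H-pyran-2-carboxylic acid
Product: 11 5-(benzyloxy)-2-(diazoacetyl)-6-(2,2-diphenyl-1,3-benzodioxol-5-yl)-4H-pyran-4-one, via acid chloride 10 (not isolated)
Conditions: (COCl)2, cat. DMF, CH2Cl2, 0 °C to rt; evaporate; CH2N2 (1.3 equiv), Et3N (1.1 equiv), THF–Et2O, −10 to 0 °C
Reagents that add atoms: diazomethane, C=[N+]=[N-]; oxalyl chloride, O=C(Cl)C(=O)Cl (chlorine of 10 only)
Why: Chlorination through the Vilsmeier intermediate and acylation of diazomethane (first stage of the Arndt–Eistert sequence, with Et3N as HCl scavenger) should work because the acid chloride has no α-hydrogen, and the small excess of CH2N2 at low temperature limits dipolar addition to the pyranone.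

Step 8
Reactants: 12 trichloroethylene, 13 benzyl alcohol
Product: 15 benzyl (E)-1,2-dichlorovinyl ether, via dichloroacetylene 14 (not isolated)
Conditions: KH, THF, 0 °C to rt
Reagents that add atoms: none
Why: KH-mediated dehydrochlorination of trichloroethylene gives dichloroacetylene, to which the alkoxide adds anti (nucleophilic addition to a haloalkyne), setting the E geometry, which is lost in the next step.

Step 9
Reactants: 15 benzyl (E)-1,2-dichlorovinyl ether
Product: 17 benzyl ethynyl ether, via lithium benzyloxyethynide 16 (not isolated)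
Conditions: n-BuLi (2.2 equiv), THF, −78 °C; MeOH, −78 °C; cold aqueous work-up, pentane, concentrated below 20 °C and used at once as a titrated solution
Reagents that add atoms: none
Why: Deprotonation and loss of LiCl give the chloroalkynyl ether, lithium–chlorine exchange gives the lithium alkynyl ether, and protonation at −78 °C gives the terminal ynol ether (the dichlorovinyl ether route to alkynyl ethers), the low temperature suppressing benzylic metalation.

Step 10
Reactants: 11 5-(benzyloxy)-2-(diazoacetyl)-6-(2,2-diphenyl-1,3-benzodioxol-5-yl)-4H-pyran-4-one, 17 benzyl ethynyl ether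
Product: 21 3,7-bis(benzyloxy)-2-(2,2-diphenyl-1,3-benzodioxol-5-yl)-5-hydroxy-4H-chromen-4-one, via pyranonylketene 18 (not isolated), via vinylcyclobutenone 19 (not isolated), via dienylketene 20 (not isolated)
Conditions: 17 (1.5 equiv), degassed ClCH2CH2Cl, LED 420–450 nm, 15–20 °C; excess 17 pumped off at 0.05 mmHg and 20 °C; toluene, 80 °C
Reagents that add atoms: none
Why: Light absorbed by the diazoketone expels N2 and shifts C8a from the carbonyl carbon to the diazo carbon (Wolff rearrangement), giving ketene 18 conjugated with the C8a=C4a bond of the pyranone; the nucleophilic CH terminus of ynol ether 17 then adds to the ketene carbon in a regiospecific [2+2] cycloaddition to give 3-benzyloxycyclobutenone 19, which on warming opens by four-electron electrocyclic cleavage to dienylketene 20. Ring A closes by six-electron disrotatory electrocyclization of 20 (ketene carbon C5 onto C4a, a 6-membered all-carbon closure), and the resulting cyclohexadienone enolizes to the chelated 5-phenol, which restores the pyranone conjugation and drives the sequence. The closest known reaction type is the Danheiser benzannulation in its diazoketone form with an alkoxyalkyne, in which a heterocyclic C=C bond serves as the vinyl component. No stereocentre persists, since the cyclobutenone carbon of 19 is racemic and becomes sp2. The regiochemistry (oxygen of 17 at C7, ketene oxygen at C5) is secured by the polarization of the ynol ether, and chemoselective excitation is secured by 420–450 nm light, which the diazoketone absorbs weakly but the 3-benzyloxy-2-aryl-4-pyranone chromophore does not, so that γ-hydrogen abstraction from the OCH2Ph group by an excited pyranone carbonyl is avoided. The ynol ether is kept at or below 20 °C and its excess removed before warming, because benzyl alkynyl ethers undergo [3,3] rearrangement near 60 °C.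

Step 11
Reactants: 21 3,7-bis(benzyloxy)-2-(2,2-diphenyl-1,3-benzodioxol-5-yl)-5-hydroxy-4H-chromen-4-one
Product: 22 3,7-bis(benzyloxy)-2-(3,4-dihydroxyphenyl)-5-hydroxy-4H-chromen-4-one
Conditions: AcOH–H2O (4:1), 100 °C
Reagents that add atoms: none
Why: Acid-catalysed ketal hydrolysis through the stabilized diaryl(aryloxy)carbenium ion should free the catechol, while benzyl ethers are stable to hot aqueous acetic acid.

Step 12
Reactants: 22 3,7-bis(benzyloxy)-2-(3,4-dihydroxyphenyl)-5-hydroxy-4H-chromen-4-one
Product: 23 bis(triethylammonium) 4-[3,7-bis(benzyloxy)-5-hydroxy-4-oxo-4H-chromen-2-yl]-1,2-phenylene bis(sulfate)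
Conditions: SO3·NEt3 (8 equiv), Et3N, DMA, 65 °C
Reagents that add atoms: sulfur trioxide–triethylamine complex, CC[N+](CC)(CC)S(=O)(=O)[O-]
Why: O-sulfation of phenols by an amine–SO3 complex should take place only at the two catechol hydroxyls, since O3 and O7 are benzylated and the 5-hydroxyl is tied up in a hydrogen bond to the C4 carbonyl.

Step 13
Reactants: 23 bis(triethylammonium) 4-[3,7-bis(benzyloxy)-5-hydroxy-4-oxo-4H-chromen-2-yl]-1,2-phenylene bis(sulfate)
Product: 25 2-[3,4-bis(sulfooxy)phenyl]-3,5,7-trihydroxy-4H-chromen-4-one (quercetin 3',4'-bis(hydrogen sulfate)), via debenzylated triethylammonium salt 24 (not isolated)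
Conditions: H2 (1 atm), 10% Pd/C, MeOH, rt; filter; sulfonic acid resin (H+ form), H2O, 0 °C; freeze-dry
Reagents that add atoms: none
Why: Hydrogenolysis of the benzyl ethers over Pd/C, to which aryl sulfate anions and the flavonol core are inert, followed by exchange of triethylammonium for protons on a cation-exchange resin, should give the free acid.

**Compound list**

1 | kojic acid [5-hydroxy-2-(hydroxymethyl)-4H-pyran-4-one] | OCc1cc(=O)c(O)co1 | starting material
2 | 2-bromo-3-hydroxy-6-(hydroxymethyl)-4H-pyran-4-one | OCc1cc(=O)c(O)c(Br)o1 | intermediate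
3 | 3-(benzyloxy)-2-bromo-6-(hydroxymethyl)-4H-pyran-4-one | OCc1cc(=O)c(OCc2ccccc2)c(Br)o1 | intermediate
4 | 4-bromocatechol | Oc1ccc(Br)cc1O | starting material
5 | dichlorodiphenylmethane | ClC(Cl)(c1ccccc1)c1ccccc1 | starting material
6 | 5-bromo-2,2-diphenyl-1,3-benzodioxole | Brc1ccc2OC(c3ccccc3)(c3ccccc3)Oc2c1 | intermediate
7 | 2-(2,2-diphenyl-1,3-benzodioxol-5-yl)-4,4,5,5-tetramethyl-1,3,2-dioxaborolane | CC1(C)OB(OC1(C)C)c1ccc2OC(c3ccccc3)(c3ccccc3)Oc2c1 | intermediate
8 | 3-(benzyloxy)-2-(2,2-diphenyl-1,3-benzodioxol-5-yl)-6-(hydroxymethyl)-4H-pyran-4-one | OCc1cc(=O)c(OCc2ccccc2)c(-c2ccc3OC(c4ccccc4)(c4ccccc4)Oc3c2)o1 | intermediate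
9 | 5-(benzyloxy)-6-(2,2-diphenyl-1,3-benzodioxol-5-yl)-4-oxo-4H-pyran-2-carboxylic acid | OC(=O)c1cc(=O)c(OCc2ccccc2)c(-c2ccc3OC(c4ccccc4)(c4ccccc4)Oc3c2)o1 | intermediate
10 | 5-(benzyloxy)-6-(2,2-diphenyl-1,3-benzodioxol-5-yl)-4-oxo-4H-pyran-2-carbonyl chloride | ClC(=O)c1cc(=O)c(OCc2ccccc2)c(-c2ccc3OC(c4ccccc4)(c4ccccc4)Oc3c2)o1 | intermediate (not isolated)
11 | 5-(benzyloxy)-2-(diazoacetyl)-6-(2,2-diphenyl-1,3-benzodioxol-5-yl)-4H-pyran-4-one | [N-]=[N+]=CC(=O)c1cc(=O)c(OCc2ccccc2)c(-c2ccc3OC(c4ccccc4)(c4ccccc4)Oc3c2)o1 | intermediate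
12 | trichloroethylene | ClC=C(Cl)Cl | starting material
13 | benzyl alcohol | OCc1ccccc1 | starting material
14 | dichloroacetylene | ClC#CCl | intermediate (not isolated)
15 | benzyl (E)-1,2-dichlorovinyl ether | Cl/C=C(/Cl)OCc1ccccc1 | intermediate
16 | lithium benzyloxyethynide | [Li]C#COCc1ccccc1 | intermediate (not isolated)
17 | benzyl ethynyl ether | C#COCc1ccccc1 | intermediate
18 | [5-(benzyloxy)-6-(2,2-diphenyl-1,3-benzodioxol-5-yl)-4-oxo-4H-pyran-2-yl]ketene | O=C=Cc1cc(=O)c(OCc2ccccc2)c(-c2ccc3OC(c4ccccc4)(c4ccccc4)Oc3c2)o1 | intermediate (not isolated)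
19 | racemic 3-(benzyloxy)-4-[5-(benzyloxy)-6-(2,2-diphenyl-1,3-benzodioxol-5-yl)-4-oxo-4H-pyran-2-yl]cyclobut-2-en-1-one | O=C1C=C(OCc2ccccc2)C1c1cc(=O)c(OCc2ccccc2)c(-c2ccc3OC(c4ccccc4)(c4ccccc4)Oc3c2)o1 | intermediate (not isolated)
20 | (3E)-3-(benzyloxy)-4-[5-(benzyloxy)-6-(2,2-diphenyl-1,3-benzodioxol-5-yl)-4-oxo-4H-pyran-2-yl]buta-1,3-dien-1-one (ketene arm and pyranone cis) | O=C=C/C(OCc1ccccc1)=C\c1cc(=O)c(OCc2ccccc2)c(-c2ccc3OC(c4ccccc4)(c4ccccc4)Oc3c2)o1 | intermediate (not isolated)
21 | 3,7-bis(benzyloxy)-2-(2,2-diphenyl-1,3-benzodioxol-5-yl)-5-hydroxy-4H-chromen-4-one | O=c1c(OCc2ccccc2)c(-c2ccc3OC(c4ccccc4)(c4ccccc4)Oc3c2)oc2cc(OCc3ccccc3)cc(O)c12 | intermediate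
22 | 3,7-bis(benzyloxy)-2-(3,4-dihydroxyphenyl)-5-hydroxy-4H-chromen-4-one | O=c1c(OCc2ccccc2)c(-c2ccc(O)c(O)c2)oc2cc(OCc3ccccc3)cc(O)c12 | intermediate
23 | bis(triethylammonium) 4-[3,7-bis(benzyloxy)-5-hydroxy-4-oxo-4H-chromen-2-yl]-1,2-phenylene bis(sulfate) | O=c1c(OCc2ccccc2)c(-c2ccc(OS(=O)(=O)[O-])c(OS(=O)(=O)[O-])c2)oc2cc(OCc3ccccc3)cc(O)c12.CC[NH+](CC)CC.CC[NH+](CC)CC | intermediate
24 | bis(triethylammonium) 4-(3,5,7-trihydroxy-4-oxo-4H-chromen-2-yl)-1,2-phenylene bis(sulfate) | O=c1c(O)c(-c2ccc(OS(=O)(=O)[O-])c(OS(=O)(=O)[O-])c2)oc2cc(O)cc(O)c12.CC[NH+](CC)CC.CC[NH+](CC)CC | intermediate (not isolated)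
25 | 2-[3,4-bis(sulfooxy)phenyl]-3,5,7-trihydroxy-4H-chromen-4-one | O=c1c(O)c(-c2ccc(OS(=O)(=O)O)c(OS(=O)(=O)O)c2)oc2cc(O)cc(O)c12 | target

**Totals**

Total step count: 13.
Longest linear sequence: 9 steps (1, 2, 5, 6, 7, 10, 11, 12, 13).

**Steps most likely to fail, with fallbacks**

Step 10. The diazoketone may absorb the long-wavelength light too weakly, or the pyranone chromophore may compete for it and degrade, or the ketene may be lost to dimerization or moisture before it meets the alkyne. The fallback generates the same ketene without light. It sets out from 11: silver-catalysed Wolff rearrangement in water (PhCO2Ag, Et3N, THF–H2O, rt) should give the homologous acid [5-(benzyloxy)-6-(2,2-diphenyl-1,3-benzodioxol-5-yl)-4-oxo-4H-pyran-2-yl]acetic acid F1. F1 is kept cold to avoid decarboxylation and converted with (COCl)2 and catalytic DMF into [5-(benzyloxy)-6-(2,2-diphenyl-1,3-benzodioxol-5-yl)-4-oxo-4H-pyran-2-yl]acetyl chloride F2. Slow addition of Et3N to F2 and 17 in CH2Cl2 at 0 to 20 °C dehydrochlorinates F2 to ketene 18, which is trapped as cyclobutenone 19. After removal of excess 17, warming in toluene at 80 °C takes 19 through 20, and the fallback returns to the route at 21.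

Step 9. Benzylic metalation by n-BuLi with Wittig-type rearrangement may compete with the vinylic deprotonation, and the product may be lost by [3,3] rearrangement if it warms during isolation. The fallback builds the alkyne by elimination from an acetal under amide base. It sets out from 13: acid-catalysed acetal exchange with chloroacetaldehyde dimethyl acetal (cat. TsOH, MeOH distilled off) should give chloroacetaldehyde dibenzyl acetal F3. NaNH2 (3 equiv) in liquid NH3 at −33 °C then removes benzyl alcohol and HCl in turn to give sodium benzyloxyethynide F4. A cold aqueous NH4Cl quench and extraction into pentane deliver the ynol ether, and the fallback returns to the route at 17.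

Step 12. The second sulfation next to an anionic sulfate may stall, and forcing it may begin to sulfate the 5-hydroxyl, so that a mixture of charged products results. The fallback uses neutral, chromatographable sulfate diesters. It sets out from 22: 2,2,2-trichloroethyl chlorosulfate (Et3N, DMAP, THF, 0 °C) should give 4-[3,7-bis(benzyloxy)-5-hydroxy-4-oxo-4H-chromen-2-yl]-1,2-phenylene bis(2,2,2-trichloroethyl) bis(sulfate) F5. Pd/C with HCO2NH4 in MeOH at rt then cleaves the trichloroethyl groups reductively and the benzyl ethers by transfer hydrogenolysis, giving diammonium 4-(3,5,7-trihydroxy-4-oxo-4H-chromen-2-yl)-1,2-phenylene bis(sulfate) F6. Cold exchange on the H+ resin as in step 13 returns the fallback to the route at 25.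

**Further compounds**

F1 | step 10 | [5-(benzyloxy)-6-(2,2-diphenyl-1,3-benzodioxol-5-yl)-4-oxo-4H-pyran-2-yl]acetic acid | OC(=O)Cc1cc(=O)c(OCc2ccccc2)c(-c2ccc3OC(c4ccccc4)(c4ccccc4)Oc3c2)o1
F2 | step 10 | [5-(benzyloxy)-6-(2,2-diphenyl-1,3-benzodioxol-5-yl)-4-oxo-4H-pyran-2-yl]acetyl chloride | ClC(=O)Cc1cc(=O)c(OCc2ccccc2)c(-c2ccc3OC(c4ccccc4)(c4ccccc4)Oc3c2)o1
F3 | step 9 | chloroacetaldehyde dibenzyl acetal [1,1-bis(benzyloxy)-2-chloroethane] | ClCC(OCc1ccccc1)OCc1ccccc1
F4 | step 9 | sodium benzyloxyethynide | [Na]C#COCc1ccccc1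
F5 | step 12 | 4-[3,7-bis(benzyloxy)-5-hydroxy-4-oxo-4H-chromen-2-yl]-1,2-phenylene bis(2,2,2-trichloroethyl) bis(sulfate) | O=c1c(OCc2ccccc2)c(-c2ccc(OS(=O)(=O)OCC(Cl)(Cl)Cl)c(OS(=O)(=O)OCC(Cl)(Cl)Cl)c2)oc2cc(OCc3ccccc3)cc(O)c12
F6 | step 12 | diammonium 4-(3,5,7-trihydroxy-4-oxo-4H-chromen-2-yl)-1,2-phenylene bis(sulfate) | O=c1c(O)c(-c2ccc(OS(=O)(=O)[O-])c(OS(=O)(=O)[O-])c2)oc2cc(O)cc(O)c12.[NH4+].[NH4+]
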